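I time L with a clock.

| flask | L | Z | time |
|---|---|---|---|
| dusk | 0.0500 M | 0.150 M |  |
| winter | 0.0250 M | 0.125 M |  |
| autumn | 0.0500 M | 0.300 M |  |
| noon | 0.0250 M | 0.0750 M | 100 s |

| run | time / s | [Q] / M |
|---|---|---|
| dusk run | 4.0 | 0.0021 |
| dusk run | 8.9 | 0.0039 |
| dusk run | 20 | 0.0108 |
| dusk run | 45 | 0.0230 |
| dusk run | 100 | 0.0363 |
| winter run | 4.0 | 0.0016 |
| winter run | 8.9 | 0.0019 |
| winter run | 20 | 0.0048 |
| winter run | 45 | 0.0085 |
| winter run | 100 | 0.0145 |
| autumn run | 4.0 | 0.0026 |
| autumn run | 8.9 | 0.0063 |
| autumn run | 20 | 0.0153 |
| autumn run | 45 | 0.0309 |
| autumn run | 100 | 0.0361 |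

(standard deviation of a reading: 4 × 10⁻⁴ M)

1. the exponent of [L] in the starting rate at the charge of the dusk run (at the point where two percent of the L have become Q) (one fixed amount of Q, the same in the runs compared)
2. the exponent of [Z] in the starting rate at the charge of the dusk run (at the point where two percent of the L have become Q)
3. Q in the noon run at 100 s, as a share of the L charged

- Overall: L + Z -> Q.
- Constant volume, constant temperature.
- What is held in complexes is read along with the free species.
- "The second partner" is Z.
- An order is taken over about fifteen percent of the charge, up and down.

In the dusk run at 20 s I read 0.0122 /s as the clock k′, which is minus the logarithm of the share of the L charged not read as Q, divided by the time; it is an average over the run up to that time. The autumn run has the L of the dusk run and twice its Z, and at that time it reads 0.0183 /s, so my reading of the Z exponent is 0.586. The winter run at that time reads 0.0107 /s. Once the Z difference is taken out with that exponent, the gap between the winter and dusk clocks gives an L exponent of 1.04. Both are readings averaged over the early run, and they carry the scatter.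

The noon run has the L charge of the winter run, so I scale the winter clock at 100 s, 0.00868 /s, by the Z ratio raised to my exponent. That gives 0.00643 /s for noon, and so 47.4% of its L as Q at 100 s.

The forecast gives exponents of 1 for L and 0.6 for Z and a noon share of 45%, lower than my figure, noting that “Doubling Z raises the rate only about 1.45-fold”.

The flask gives exponents of 1.0 for L and 0.59 for Z, and 49.8% for the noon run at 100 s.

    L + Z → Q (0.2110 /M/s)
    Q + Z → X (0.08150 /M/s)
    2 Z ⇌ Z2, settled at all times (30.00 /M)
    L + Z + Q → 2 Q (14.80 /M²/s)

That noon share puts the noon clock at 0.00689 /s, higher than my 0.00643 /s. Both of these clocks stand for 100 s, and mine rests on a winter reading with a scatter of 4 × 10⁻⁴ M. The clock of the dusk run, read at different times, does move. Its early rate per L charged, nearly the clock at the start, is 0.00927 /s. Its clock is higher at 20 s, at 0.0122 /s, and at 100 s it stands at 0.0129 /s.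

(All runs are simulated for substances that don't exist; noise was put on by code.)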